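## Retrosynthetic overview

1. Target ⇐ isopropenyl ketone: a catalyst-controlled ketone reduction sets the side-chain (R)-carbinol last.
2. Isopropenyl ketone ⇐ bromochloro alkynol + a bis-allylic alcohol: a ruthenium-catalysed alkyne/allylic-alcohol coupling forms the side-chain C–C bond, the 1,1-disubstituted alkene and the enone in one step.
3. Bromochloro alkynol ⇐ enynol: a new titanium-alkoxide-directed anti-Markovnikov bromochlorination sets C3–Cl and C4–Br from the C1 hydroxyl, before any other alkene is present.
4. Enynol ⇐ hydroxy aldehyde ⇐ cyclohexene diol ⇐ acyclic diene diol: the only ring, the cyclohexene, is closed by ring-closing metathesis.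
5. Diene diol ⇐ 2,2-disubstituted epoxy alcohol ⇐ 2-allyl allylic alcohol ⇐ propargyl alcohol + allyl Grignard: C1 is set by Sharpless epoxidation; the epoxide is a transient ring opened by methallyl Grignard.

Assumption: the target is taken exactly as drawn, i.e. (1S,3S,4S)-4-bromo-3-chloro-1-[(5R)-5-hydroxy-6-methylhepta-1,6-dien-2-yl]-4-methylcyclohexan-1-ol (ring OH and Cl cis, Br trans to both); the Grignard solutions, ClTi(OiPr)3, CpRu(MeCN)3PF6 and the Ohira–Bestmann reagent are taken as purchased.

## Route

Step 1
Reactants: 1 prop-2-yn-1-ol; 2 allylmagnesium bromide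
Product: 3 2-methylidenepent-4-en-1-ol
Conditions: 2 (2.5 equiv), CuI (10 mol%), Et2O, 0 °C to rt; aq. NH4Cl
Reagents that add atoms: none
Why: Hydroxyl-assisted, copper-catalysed anti carbomagnesiation of propargyl alcohol (one equivalent of 2 makes the magnesium alkoxide, the next adds allyl to the internal alkyne carbon through a five-membered magnesium chelate) gives the 2-substituted allylic alcohol on protonation; no stereocentre is formed.

Step 2
Reactants: 3 2-methylidenepent-4-en-1-ol
Product: 4 [(2S)-2-(prop-2-en-1-yl)oxiran-2-yl]methanol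
Conditions: Ti(OiPr)4 (10 mol%), L-(+)-diisopropyl tartrate (12 mol%), t-BuOOH (2 equiv, anhydrous), 4 Å MS, CH2Cl2, −20 °C
Reagents that add atoms: tert-butyl hydroperoxide, CC(C)(C)OO
Why: Sharpless asymmetric epoxidation touches only the allylic alkene, and the L-(+)-tartrate catalyst delivers oxygen in the same facial sense as allyl alcohol → (S)-glycidol, giving the (S)-epoxy alcohol that becomes the C1 carbinol centre.

Step 3
Reactants: 4 [(2S)-2-(prop-2-en-1-yl)oxiran-2-yl]methanol; 5 (2-methylprop-2-en-1-yl)magnesium chloride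
Product: 6 (2S)-2-(3-methylbut-3-en-1-yl)pent-4-ene-1,2-diol
Conditions: 5 (3 equiv), CuI (10 mol%), THF, −40 to 0 °C; aq. NH4Cl
Reagents that add atoms: none
Why: Copper-catalysed SN2 opening of the epoxide at its unsubstituted CH2 by the allylic Grignard reagent (one equivalent is spent on the free hydroxyl) leaves the quaternary stereocentre untouched.

Step 4
Reactants: 6 (2S)-2-(3-methylbut-3-en-1-yl)pent-4-ene-1,2-diol
Product: 7 (1S)-1-(hydroxymethyl)-4-methylcyclohex-3-en-1-ol
Conditions: second-generation Grubbs catalyst RuCl2(=CHPh)(H2IMes)(PCy3) (3 mol%), CH2Cl2 (0.01 M), 40 °C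
Reagents that add atoms: none
Why: Ring-closing olefin metathesis between the allyl alkene and the 1,1-disubstituted alkene closes the six-membered ring with the trisubstituted C3=C4 alkene; the free diol is tolerated and the stereocentre is unaffected.

Step 5
Reactants: 7 (1S)-1-(hydroxymethyl)-4-methylcyclohex-3-en-1-ol
Product: 8 (1S)-1-hydroxy-4-methylcyclohex-3-ene-1-carbaldehyde
Conditions: 2-iodoxybenzoic acid (IBX, 1.5 equiv), DMSO, 23 °C; used crude
Reagents that add atoms: none
Why: IBX oxidation converts the primary alcohol of a 1,2-diol to the aldehyde without glycol cleavage and leaves the tertiary alcohol and the alkene alone.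

Step 6
Reactants: 8 (1S)-1-hydroxy-4-methylcyclohex-3-ene-1-carbaldehyde; 9 dimethyl (1-diazo-2-oxopropyl)phosphonate
Product: 10 (1S)-1-ethynyl-4-methylcyclohex-3-en-1-ol
Conditions: 9 (1.3 equiv), K2CO3 (2.5 equiv), MeOH, 0 °C to rt
Reagents that add atoms: none
Why: Seyferth–Gilbert homologation under Ohira–Bestmann conditions (Horner–Wadsworth–Emmons-type addition of the diazomethylphosphonate anion, loss of N2 and 1,2-hydride shift) gives the terminal alkyne; the adjacent quaternary carbinol centre cannot epimerise.

Step 7
Reactants: 10 (1S)-1-ethynyl-4-methylcyclohex-3-en-1-ol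
Product: 12 (1S,3S,4S)-4-bromo-3-chloro-1-ethynyl-4-methylcyclohexan-1-ol, via chlorotitanium alkoxide 11 (not isolated)
Conditions: ClTi(OiPr)3 (1.2 equiv), CH2Cl2, rt, then i-PrOH stripped in vacuo; NBS (1.1 equiv), hexane/CH2Cl2, −30 to −20 °C; aq. NaHCO3
Reagents that add atoms: N-bromosuccinimide, O=C1CCC(=O)N1Br; chlorotitanium triisopropoxide ClTi(OiPr)3, CC(C)O[Ti](Cl)(OC(C)C)OC(C)C
Why: Proposed new method: the tertiary alkoxide is held on titanium as RO–TiCl(OiPr)2, NBS forms the bromonium ion on the alkene face anti to this bulky group, and the titanium-bound chloride is handed to the nearer alkene carbon (C3) by axial attack through a six-membered chair-like transition state (trans-diaxial opening), which overrides the Markovnikov preference for the tertiary carbon and gives C3–Cl cis and C4–Br trans to the hydroxyl (3S,4S) while the less nucleophilic alkyne is left alone; the closest known reaction type is the titanium-alkoxide-mediated bromochlorination of allylic alcohols with NBS and ClTi(OiPr)3, here extended to a cyclic tertiary homoallylic alcohol with reversed regiochemistry.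

Step 8
Reactants: 13 acrolein; 14 isopropenylmagnesium bromide
Product: 15 2-methylpenta-1,4-dien-3-ol (racemic)
Conditions: THF, −78 °C; aq. NH4Cl
Reagents that add atoms: none
Why: 1,2-Addition of the alkenyl Grignard reagent to the aldehyde of acrolein at low temperature gives the bis-allylic alcohol, whose stereocentre is erased in step 9.

Step 9
Reactants: 12 (1S,3S,4S)-4-bromo-3-chloro-1-ethynyl-4-methylcyclohexan-1-ol; 15 2-methylpenta-1,4-dien-3-ol
Product: 17 6-[(1S,3S,4S)-4-bromo-3-chloro-1-hydroxy-4-methylcyclohexyl]-2-methylhepta-1,6-dien-3-one, via dienol 16 (not isolated)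
Conditions: CpRu(MeCN)3PF6 (10 mol%), 15 (2 equiv), acetone, rt
Reagents that add atoms: none
Why: Ruthenium-catalysed alkene–alkyne coupling (Trost Alder-ene type) joins the internal alkyne carbon to the terminal carbon of the monosubstituted alkene via a ruthenacyclopentene (branched selectivity helped by the propargylic hydroxyl), β-hydride elimination of the carbinol C–H gives dienol 16, and tautomerisation gives the enone; no stereocentre is formed and the ring centres are untouched.

Step 10
Reactants: 17 6-[(1S,3S,4S)-4-bromo-3-chloro-1-hydroxy-4-methylcyclohexyl]-2-methylhepta-1,6-dien-3-one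
Product: 18 (1S,3S,4S)-4-bromo-3-chloro-1-[(5R)-5-hydroxy-6-methylhepta-1,6-dien-2-yl]-4-methylcyclohexan-1-ol
Conditions: (S)-2-methyl-CBS-oxazaborolidine (0.5 equiv), catecholborane (3 equiv), toluene, −78 °C; MeOH, then pH 7 buffer
Reagents that add atoms: none
Why: Corey–Bakshi–Shibata reduction with the isopropenyl group as the large substituent gives the (R)-carbinol from the (S)-catalyst (same sense as acetophenone → (R)-1-phenylethanol), and catecholborane at −78 °C spares the alkenes and both halides.

## Compound list

1 | prop-2-yn-1-ol | C#CCO | starting material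
2 | allylmagnesium bromide | C=CC[Mg]Br | starting material
3 | 2-methylidenepent-4-en-1-ol | C=CCC(=C)CO | intermediate
4 | [(2S)-2-(prop-2-en-1-yl)oxiran-2-yl]methanol | OC[C@@]1(CC=C)CO1 | intermediate
5 | (2-methylprop-2-en-1-yl)magnesium chloride | C=C(C)C[Mg]Cl | starting material
6 | (2S)-2-(3-methylbut-3-en-1-yl)pent-4-ene-1,2-diol | OC[C@](CC=C)(O)CCC(C)=C | intermediate
7 | (1S)-1-(hydroxymethyl)-4-methylcyclohex-3-en-1-ol | OC[C@]1(O)CCC(C)=CC1 | intermediate
8 | (1S)-1-hydroxy-4-methylcyclohex-3-ene-1-carbaldehyde | O=C[C@]1(O)CCC(C)=CC1 | intermediate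
9 | dimethyl (1-diazo-2-oxopropyl)phosphonate | COP(=O)(OC)C(=[N+]=[N-])C(C)=O | starting material
10 | (1S)-1-ethynyl-4-methylcyclohex-3-en-1-ol | C#C[C@]1(O)CCC(C)=CC1 | intermediate
11 | chlorobis(propan-2-olato)titanium (1S)-1-ethynyl-4-methylcyclohex-3-en-1-olate (formed in the flask) | C#C[C@]1(O[Ti](Cl)(OC(C)C)OC(C)C)CCC(C)=CC1 | intermediate
12 | (1S,3S,4S)-4-bromo-3-chloro-1-ethynyl-4-methylcyclohexan-1-ol | C#C[C@]1(O)CC[C@](C)(Br)[C@@H](Cl)C1 | intermediate
13 | acrolein (prop-2-enal) | C=CC=O | starting material
14 | isopropenylmagnesium bromide | C=C(C)[Mg]Br | starting material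
15 | 2-methylpenta-1,4-dien-3-ol (racemic) | C=CC(O)C(C)=C | intermediate
16 | 6-[(1S,3S,4S)-4-bromo-3-chloro-1-hydroxy-4-methylcyclohexyl]-2-methylhepta-1,3,6-trien-3-ol (formed in the flask) | C=C(C)C(O)=CCC(=C)[C@]1(O)CC[C@](C)(Br)[C@@H](Cl)C1 | intermediate
17 | 6-[(1S,3S,4S)-4-bromo-3-chloro-1-hydroxy-4-methylcyclohexyl]-2-methylhepta-1,6-dien-3-one | C=C(C)C(=O)CCC(=C)[C@]1(O)CC[C@](C)(Br)[C@@H](Cl)C1 | intermediate
18 | (1S,3S,4S)-4-bromo-3-chloro-1-[(5R)-5-hydroxy-6-methylhepta-1,6-dien-2-yl]-4-methylcyclohexan-1-ol | C=C(C)[C@H](O)CCC(=C)[C@]1(O)CC[C@](C)(Br)[C@@H](Cl)C1 | target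

## Step count and risks

Total steps: 10. Longest linear sequence: 9 (steps 1–7, 9, 10); step 8 is a one-step side branch.

**Most likely to fail, first: step 7 (the proposed new step).** The risks are bromoetherification by the C1 oxygen (giving a 7-oxabicyclo[2.2.1]heptane), Markovnikov chloride delivery to the tertiary carbon, and weak facial control. The fallback uses known chemistry, sets out from 10 and comes back at 12. The elements of BrCl are added in the conventional Markovnikov anti sense with tetrabutylammonium dichlorobromate (CH2Cl2, −40 °C). After chromatographic removal of the other facial isomer (facial selectivity here is expected to be modest), this gives the tertiary chloride (1S,3R,4R)-3-bromo-4-chloro-1-ethynyl-4-methylcyclohexan-1-ol F1. Warming F1 in toluene (90–100 °C) brings about the known thermal 1,2-interchange of vicinal trans-diaxial halogens (diaxial-to-diequatorial dyotropic rearrangement, each halogen staying on its own face). This moves bromine to the tertiary carbon and chlorine to the secondary carbon and gives 12. The rearrangement is an equilibrium of uncertain position, so unchanged F1 is separated and recycled.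

**Second: step 9.** The bis-allylic alcohol 15 may isomerise or the vinyl ketone product may not survive the cationic ruthenium catalyst, and the hindered, halogenated alkyne may couple slowly. The fallback gives up the one-step redox-neutral union and builds the enone stepwise through an aldehyde; it still relies on a ruthenium coupling, so it answers a failure of partner 15 but not of alkyne 12 itself. It sets out from 12 and comes back at 17. Compound 12 is coupled with plain allyl alcohol under the same catalyst, which gives the aldehyde 4-[(1S,3S,4S)-4-bromo-3-chloro-1-hydroxy-4-methylcyclohexyl]pent-4-enal F2, expected to be present largely as its spiro-lactol (6S,8S,9S)-9-bromo-8-chloro-9-methyl-5-methylidene-1-oxaspiro[5.5]undecan-2-ol F3. Excess isopropenylmagnesium bromide 14 (THF, −78 to −20 °C) opens the lactol to the carbinol-epimeric diol (1S,3S,4S)-4-bromo-3-chloro-1-(5-hydroxy-6-methylhepta-1,6-dien-2-yl)-4-methylcyclohexan-1-ol F4. MnO2 in CH2Cl2 then oxidises only the secondary allylic alcohol and gives 17.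

**Third: step 6.** The unprotected tertiary α-hydroxy aldehyde 8 may dimerise or undergo α-ketol rearrangement under K2CO3/MeOH before homologation. The fallback is a protecting-group detour that never exposes the free α-ketol to base; it sets out from 7 and comes back at 10. Both hydroxyls are silylated (TESOTf, 2,6-lutidine, CH2Cl2) to triethyl{[(1S)-4-methyl-1-(triethylsilyloxy)cyclohex-3-en-1-yl]methoxy}silane F5. A Swern oxidation (oxalyl chloride, DMSO, Et3N) cleaves and oxidises only the primary silyl ether to (1S)-4-methyl-1-(triethylsilyloxy)cyclohex-3-ene-1-carbaldehyde F6. Homologation with 9 (K2CO3, MeOH) gives {[(1S)-1-ethynyl-4-methylcyclohex-3-en-1-yl]oxy}triethylsilane F7, and Bu4NF in THF frees the tertiary alcohol to give 10.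

## Further compounds

F1 | step 7 | (1S,3R,4R)-3-bromo-4-chloro-1-ethynyl-4-methylcyclohexan-1-ol | C#C[C@]1(O)CC[C@](Cl)(C)[C@H](Br)C1
F2 | step 9 | 4-[(1S,3S,4S)-4-bromo-3-chloro-1-hydroxy-4-methylcyclohexyl]pent-4-enal | O=CCCC(=C)[C@]1(O)CC[C@](C)(Br)[C@@H](Cl)C1
F3 | step 9 | (6S,8S,9S)-9-bromo-8-chloro-9-methyl-5-methylidene-1-oxaspiro[5.5]undecan-2-ol (both anomers) | OC1CCC(=C)[C@]2(O1)CC[C@](C)(Br)[C@@H](Cl)C2
F4 | step 9 | (1S,3S,4S)-4-bromo-3-chloro-1-(5-hydroxy-6-methylhepta-1,6-dien-2-yl)-4-methylcyclohexan-1-ol (both side-chain C5 epimers) | C=C(C)C(O)CCC(=C)[C@]1(O)CC[C@](C)(Br)[C@@H](Cl)C1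
F5 | step 6 | triethyl{[(1S)-4-methyl-1-(triethylsilyloxy)cyclohex-3-en-1-yl]methoxy}silane | CC[Si](CC)(CC)OC[C@]1(O[Si](CC)(CC)CC)CCC(C)=CC1
F6 | step 6 | (1S)-4-methyl-1-(triethylsilyloxy)cyclohex-3-ene-1-carbaldehyde | O=C[C@]1(O[Si](CC)(CC)CC)CCC(C)=CC1
F7 | step 6 | {[(1S)-1-ethynyl-4-methylcyclohex-3-en-1-yl]oxy}triethylsilane | C#C[C@]1(O[Si](CC)(CC)CC)CCC(C)=CC1
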